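Flavanone locants are used throughout: plain for the anisyl half, doubly primed for the phenol half.
Cuts: the 4'''-O protecting group, then C4a–C5 and C4a''–C5'' of both rings A, then O1–C8a/O1''–C8a'', C4–C4a/C4''–C4a'', C2''–C3'' and C3–C3''.
Enabling feature: each ring A (C4a, C5, C6, C7, C8, C8a, with oxygen on C5, C7 and C8a) is a folded triketide. A 2,3-dihydropyran-4-one ring C (O1, C2, C3, C4, C4a, C8a) already ties the C8a oxygen up as O1 and holds C4a–H cis to C8 across C4a=C8a, so a ketene carbon C5 on the C8–C7–C6 arm can only bond to C4a.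
Forward: the C2–C3–C3''–C2'' backbone is joined linearly (alkylation, then aldol on a γ-lactone). Both acyl ends are then extended by the six-carbon keto-dioxinone unit, both rings C close together, and both rings A close last in one thermolysis.
Stereochemistry: C2 comes from asymmetric transfer hydrogenation, C3 from chelate-controlled anti alkylation, and C3'' from attack on the lactone enolate opposite the cis aryl/ester pair. C2'' comes from the chair aldol transition state of the ring-fixed (E)-enolate, and no later step touches the four centres.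

Key step: step 10

Remark: the (S,S)-catalyst of step 1 is assumed to give the (S)-carbinol, as it does with simple aryl alkyl ketones; if the sense were opposite, the (R,R)-catalyst would be used.

Step 1
Reactants: 1 methyl 3-(4-methoxyphenyl)-3-oxopropanoate
Product: 2 methyl (3S)-3-hydroxy-3-(4-methoxyphenyl)propanoate
Conditions: RuCl[(S,S)-TsDPEN](p-cymene) (1 mol %), HCO2H/Et3N azeotrope, 30 °C
Reagents that add atoms: none
Why: Noyori–Ikariya asymmetric transfer hydrogenation reduces the aryl ketone through the six-membered Ru–H/N–H transition state, in which the CH/π contact between the aryl ring and the p-cymene ligand of the (S,S)-catalyst directs hydride to the face that gives the (S)-carbinol C2, while the ester is inert.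

Step 2
Reactants: 2 methyl (3S)-3-hydroxy-3-(4-methoxyphenyl)propanoate; 3 methyl bromoacetate
Product: 6 methyl (2S,3R)-2-(4-methoxyphenyl)-5-oxooxolane-3-carboxylate (cis lactone), via dilithium alkoxide-enolate 4 (not isolated), via anti hydroxy diester 5 (not isolated)
Conditions: LiN(iPr)2 (2.2 equiv), THF, −78 to −20 °C; 3, −78 to −40 °C; AcOH, −78 °C; crude 5, PPTS (cat.), PhMe, 50 °C
Reagents that add atoms: none
Why: Fráter–Seebach alkylation: in the lithium-bridged six-membered chelate 4 (O1, C2, C3 and C4 in the ring) the reactive α-bromo ester attacks C3 from the side away from the aryl group and so places C3'' anti to the C2 oxygen (3R), after which mild acid-catalysed lactonisation of the γ-hydroxy ester gives the cis lactone without breaking the C2–O bond.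

Step 3
Reactants: 7 4-hydroxybenzaldehyde
Product: 8 4-(methoxymethoxy)benzaldehyde
Conditions: MOMCl, K2CO3, acetone, 0 °C to rt
Reagents that add atoms: chloromethyl methyl ether, COCCl
Why: Standard O-alkylation of a phenoxide with an α-chloro ether (MOM protection); the acetal should survive every basic, fluoride and thermal step that follows and comes off under mild acid at the end.

Step 4
Reactants: 6 methyl (2S,3R)-2-(4-methoxyphenyl)-5-oxooxolane-3-carboxylate; 8 4-(methoxymethoxy)benzaldehyde
Product: 10 methyl (2S,3R,4S)-4-{(R)-hydroxy[4-(methoxymethoxy)phenyl]methyl}-2-(4-methoxyphenyl)-5-oxooxolane-3-carboxylate, via lithium lactone enolate 9 (not isolated)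
Conditions: LiN(iPr)2 (1.05 equiv), THF, −78 °C; 8, −78 °C; AcOH, −78 °C
Reagents that add atoms: none
Why: Aldol addition of a γ-butyrolactone lithium enolate of the kind used for lignan lactones: kinetic deprotonation takes the unhindered C3'' methylene, the aldehyde approaches the ring face opposite the cis aryl and ester groups (C3'' trans to the C3 substituent), and the ring-fixed (E)-enolate should react through a Zimmerman–Traxler chair to give the anti carbinol C2'', any carbinol epimer being removed by chromatography.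

Step 5
Reactants: 10 methyl (2S,3R,4S)-4-{(R)-hydroxy[4-(methoxymethoxy)phenyl]methyl}-2-(4-methoxyphenyl)-5-oxooxolane-3-carboxylate
Product: 11 (2R,3S)-2-[(S)-hydroxy(4-methoxyphenyl)methyl]-3-{(R)-hydroxy[4-(methoxymethoxy)phenyl]methyl}-N1,N4-dimethoxy-N1,N4-dimethylbutanediamide
Conditions: MeNH(OMe)·HCl, AlMe3 (8 equiv each), CH2Cl2, 0 to 35 °C; aq. potassium sodium tartrate
Reagents that add atoms: N,O-dimethylhydroxylamine hydrochloride, CNOC.Cl
Why: Weinreb aminolysis by the aluminium amide formed in the flask turns both the lactone carbonyl C4'' and the ester carbonyl C4 into N-methoxy-N-methylamides, a reaction routinely run on unprotected aldol adducts because the aluminium alkoxides neither retro-aldolise nor enolise.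

Step 6
Reactants: 11 (2R,3S)-2-[(S)-hydroxy(4-methoxyphenyl)methyl]-3-{(R)-hydroxy[4-(methoxymethoxy)phenyl]methyl}-N1,N4-dimethoxy-N1,N4-dimethylbutanediamide
Product: 12 bis(triethylsilyl) ether of 11
Conditions: TESCl, imidazole, DMAP (cat.), DMF, 0 °C to rt
Reagents that add atoms: chlorotriethylsilane, CC[Si](Cl)(CC)CC
Why: Silylation of both benzylic alcohols directly after work-up blocks relactonisation and retro-aldol cleavage in the basic acylation step, and triethylsilyl is chosen because it comes off under the mild acid that later closes rings C.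

Step 7
Reactants: 13 2,2,6-trimethyl-4H-1,3-dioxin-4-one; 14 acetyl chloride
Product: 16 2,2-dimethyl-6-(2-oxopropyl)-4H-1,3-dioxin-4-one, via lithium dienolate 15 (not isolated)
Conditions: 13 (2 equiv), LiN(SiMe3)2 (2 equiv), THF, −78 °C; 14 (1 equiv), −78 °C; 1 M HCl
Reagents that add atoms: none
Why: γ-Selective C-acylation of the extended lithium dienolate of the dioxinone by an acid chloride (vinylogous Claisen condensation), with the second equivalent of dienolate serving as base for the more acidic product.

Step 8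
Reactants: 12 bis(triethylsilyl) ether of 11; 16 2,2-dimethyl-6-(2-oxopropyl)-4H-1,3-dioxin-4-one
Product: 18 6,6'-{(5R,6S)-5-[(S)-(4-methoxyphenyl)(triethylsilyloxy)methyl]-6-{(R)-[4-(methoxymethoxy)phenyl](triethylsilyloxy)methyl}-2,4,7,9-tetraoxodecane-1,10-diyl}bis(2,2-dimethyl-4H-1,3-dioxin-4-one), via dilithium dianion 17 (not isolated)
Conditions: 16 (6 equiv), LiN(iPr)2 (12 equiv), THF, −78 to −40 °C; 12, −78 to −20 °C; AcOH, −78 °C
Reagents that add atoms: none
Why: Claisen-type acylation of a 1,3-dicarbonyl dianion at its terminal, more basic carbon (C4a, C4a'') by Weinreb amides, the established entry to diketo-dioxinones; the chelated tetrahedral adducts survive until the cold acidic quench, which prevents over-addition and keeps C3 and C3'' from enolising.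

Step 9
Reactants: 18 bis(diketo-dioxinone) bis(triethylsilyl) ether
Product: 20 (2S,3R,2'R,3'S)-6,6'-bis[(2,2-dimethyl-4-oxo-4H-1,3-dioxin-6-yl)methyl]-2-(4-methoxyphenyl)-2'-[4-(methoxymethoxy)phenyl]-2,2',3,3'-tetrahydro-[3,3'-bipyran]-4,4'-dione, via desilylated diol 19 (not isolated)
Conditions: 48 % aq. HF, MeCN, 0 °C to rt
Reagents that add atoms: none
Why: Acidic desilylation followed by the well-known cyclodehydration of δ-hydroxy-β-diketones to 2,3-dihydropyran-4-ones: each freed hydroxyl adds to the unhindered C8a carbonyl of its own chain (six-membered hemiketal) and loss of water gives the vinylogous ester with the C2–O and C2''–O bonds intact, whereas closure on the neighbouring C4 carbonyl would meet a fully branched centre, give a cis-substituted five-membered ring and could not occur on both sides, since that would demand a trans-fused bicyclo[3.3.0]octane.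

Step 10
Reactants: 20 3,3'-linked bis[2-aryl-6-(dioxinonylmethyl)-2,3-dihydropyran-4-one]
Product: 22 (2S,3R,2''R,3''S)-5,7,5'',7''-tetrahydroxy-4'-methoxy-4'''-(methoxymethoxy)-3,3''-biflavanone, via bis(acylketene) 21 (not isolated)
Conditions: dry PhMe (1 mM), 4 Å MS, Ar, 110 °C
Reagents that add atoms: none
Why: Proposed new method: at about 110 °C each dioxinone loses acetone by retro-[4+2] cleavage to give an acylketene (the two ends react independently, 21 being their formal sum), and enolisation of its C7 ketone toward the doubly activated C8 methylene gives the (Z)-dienylketene C4a=C8a–C8=C7(OH)–C6=C5=O. Each ring A then closes by a thermal disrotatory 6π electrocyclisation that joins C4a to the ketene carbon C5 (equivalently a six-membered intramolecular C-acylation of the enol-ether β-carbon), and two proton shifts aromatise the cyclohexadienone to the 5,7-dihydroxy ring. The closest known reaction types are the acylketene route from diketo-dioxinones to resorcylates and the dienylketene-to-phenol closure that ends the Danheiser benzannulation; what is new is the Claisen-type fold onto the C–H of a dihydropyranone, run twice in one molecule. No stereocentre is formed, and the neutral aprotic medium should leave C2, C3, C3'' and C2'' untouched. The step needs C-acylation at C4a in preference to O-acylation, aldol-type folding and intermolecular ketene capture: the C8a oxygen is already alkylated as O1, so 4-hydroxy-2-pyrone formation is blocked, ring C holds C4 trans to C8 across C4a=C8a, so C6 cannot reach C4 while C4a–H lies cis to C8, and millimolar dilution in dry toluene should suppress dimerisation, hydrolysis and capture by product phenols.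

Step 11
Reactants: 22 4'''-O-MOM ether of the target
Product: 23 (2S,3R,2''R,3''S)-5,7,5'',7'',4'''-pentahydroxy-4'-methoxy-3,3''-biflavanone (CNP0196568.3)
Conditions: HCl (1.25 M in MeOH), 40 °C
Reagents that add atoms: none
Why: Acid-catalysed transacetalisation of the aryl MOM ether in methanol; trans-2,3-disubstituted flavanones are configurationally stable under mild acid, and base, which would open ring C, is avoided.

Compound list
1 | methyl 3-(4-methoxyphenyl)-3-oxopropanoate | COC(=O)CC(=O)c1ccc(OC)cc1 | starting material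
2 | methyl (3S)-3-hydroxy-3-(4-methoxyphenyl)propanoate | COc1ccc([C@@H](O)CC(=O)OC)cc1 | intermediate
3 | methyl bromoacetate | COC(=O)CBr | starting material
4 | dilithium alkoxide-enolate of 2 (chelated dianion) | [Li+].[Li+].COc1ccc([C@@H]([O-])/C=C(\[O-])OC)cc1 | intermediate
5 | dimethyl (2R)-2-[(S)-hydroxy(4-methoxyphenyl)methyl]butanedioate | COc1ccc([C@@H](O)[C@H](C(=O)OC)CC(=O)OC)cc1 | intermediate
6 | methyl (2S,3R)-2-(4-methoxyphenyl)-5-oxooxolane-3-carboxylate | COc1ccc([C@H]2OC(=O)C[C@H]2C(=O)OC)cc1 | intermediate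
7 | 4-hydroxybenzaldehyde | O=Cc1ccc(O)cc1 | starting material
8 | 4-(methoxymethoxy)benzaldehyde | COCOc1ccc(C=O)cc1 | intermediate
9 | lithium enolate of lactone 6 | [Li+].COc1ccc([C@H]2OC([O-])=C[C@H]2C(=O)OC)cc1 | intermediate
10 | methyl (2S,3R,4S)-4-{(R)-hydroxy[4-(methoxymethoxy)phenyl]methyl}-2-(4-methoxyphenyl)-5-oxooxolane-3-carboxylate | COc1ccc([C@H]2OC(=O)[C@H]([C@@H](O)c3ccc(OCOC)cc3)[C@H]2C(=O)OC)cc1 | intermediate
11 | (2R,3S)-2-[(S)-hydroxy(4-methoxyphenyl)methyl]-3-{(R)-hydroxy[4-(methoxymethoxy)phenyl]methyl}-N1,N4-dimethoxy-N1,N4-dimethylbutanediamide | COc1ccc([C@@H](O)[C@H](C(=O)N(C)OC)[C@H](C(=O)N(C)OC)[C@@H](O)c2ccc(OCOC)cc2)cc1 | intermediate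
12 | bis(triethylsilyl) ether of 11 | COc1ccc([C@@H](O[Si](CC)(CC)CC)[C@H](C(=O)N(C)OC)[C@H](C(=O)N(C)OC)[C@@H](O[Si](CC)(CC)CC)c2ccc(OCOC)cc2)cc1 | intermediate
13 | 2,2,6-trimethyl-4H-1,3-dioxin-4-one | CC1=CC(=O)OC(C)(C)O1 | starting material
14 | acetyl chloride | CC(=O)Cl | starting material
15 | lithium dienolate of 13 | [Li+].C=C1C=C([O-])OC(C)(C)O1 | intermediate
16 | 2,2-dimethyl-6-(2-oxopropyl)-4H-1,3-dioxin-4-one | CC(=O)CC1=CC(=O)OC(C)(C)O1 | intermediate
17 | dilithium dianion of 16 | [Li+].[Li+].C=C([O-])C=C1C=C([O-])OC(C)(C)O1 | intermediate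
18 | 6,6'-{(5R,6S)-5-[(S)-(4-methoxyphenyl)(triethylsilyloxy)methyl]-6-{(R)-[4-(methoxymethoxy)phenyl](triethylsilyloxy)methyl}-2,4,7,9-tetraoxodecane-1,10-diyl}bis(2,2-dimethyl-4H-1,3-dioxin-4-one) | COc1ccc([C@@H](O[Si](CC)(CC)CC)[C@H](C(=O)CC(=O)CC2=CC(=O)OC(C)(C)O2)[C@H](C(=O)CC(=O)CC2=CC(=O)OC(C)(C)O2)[C@@H](O[Si](CC)(CC)CC)c2ccc(OCOC)cc2)cc1 | intermediate
19 | desilylated diol of 18 | COc1ccc([C@@H](O)[C@H](C(=O)CC(=O)CC2=CC(=O)OC(C)(C)O2)[C@H](C(=O)CC(=O)CC2=CC(=O)OC(C)(C)O2)[C@@H](O)c2ccc(OCOC)cc2)cc1 | intermediate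
20 | (2S,3R,2'R,3'S)-6,6'-bis[(2,2-dimethyl-4-oxo-4H-1,3-dioxin-6-yl)methyl]-2-(4-methoxyphenyl)-2'-[4-(methoxymethoxy)phenyl]-2,2',3,3'-tetrahydro-[3,3'-bipyran]-4,4'-dione | COc1ccc([C@H]2OC(CC3=CC(=O)OC(C)(C)O3)=CC(=O)[C@@H]2[C@@H]2C(=O)C=C(CC3=CC(=O)OC(C)(C)O3)O[C@H]2c2ccc(OCOC)cc2)cc1 | intermediate
21 | bis(acylketene): the bipyrandione of 20 bearing 2,4-dioxobut-3-en-1-yl groups at C6 and C6' | COc1ccc([C@H]2OC(CC(=O)C=C=O)=CC(=O)[C@@H]2[C@@H]2C(=O)C=C(CC(=O)C=C=O)O[C@H]2c2ccc(OCOC)cc2)cc1 | intermediate
22 | (2S,3R,2''R,3''S)-5,7,5'',7''-tetrahydroxy-4'-methoxy-4'''-(methoxymethoxy)-3,3''-biflavanone | COc1ccc([C@H]2Oc3cc(O)cc(O)c3C(=O)[C@@H]2[C@@H]2C(=O)c3c(O)cc(O)cc3O[C@H]2c2ccc(OCOC)cc2)cc1 | intermediate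
23 | (2S,3R,2''R,3''S)-5,7,5'',7'',4'''-pentahydroxy-4'-methoxy-3,3''-biflavanone | COc1ccc([C@H]2Oc3cc(O)cc(O)c3C(=O)[C@@H]2[C@@H]2C(=O)c3c(O)cc(O)cc3O[C@H]2c2ccc(O)cc2)cc1 | target

Total step count: 11. Longest linear sequence: 9 steps (1, 2, 4, 5, 6, 8, 9, 10, 11).

Steps most likely to fail

1) Step 10.
- What may go wrong: ketene capture between molecules (dimerisation, acylation of phenols already formed), capture by adventitious water followed by decarboxylation, or enolisation at C8 too slow for ring closure to compete.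
- Fallback (known chemistry, sets out from 20, returns at 22): 20 is heated in toluene in the presence of methanol, the routine trapping of dioxinone-derived acylketenes by an alcohol, to give the bis(β-keto methyl ester) F1. Brief treatment with NaOMe in MeOH at 0 °C and an acidic quench then bring about the base-induced Claisen (Dieckmann-type) fold by which 3,5,7-trioxo esters are known to give acylphloroglucinols. C4a, the α-carbon of the C8-deprotonated vinylogous ester, attacks the ester carbon C5, and 22 results.

2) Step 9.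
- What may go wrong: addition of a freed hydroxyl to the carbonyl of the neighbouring chain instead of its own C8a carbonyl, acid-induced loss of water across C2–C3 (which would erase two stereocentres), or premature aldol-type aromatisation of the diketo-dioxinone.
- Fallback (sets out from 12, returns at 20): rings C are closed before the dioxinone is present, at a stage where only conjugate addition is productive. HC≡CMgBr converts both Weinreb amides into the bis(ynone) F2. Desilylation with HF·pyridine and AgOTf-catalysed 6-endo-dig oxa-Michael cyclisation of the β-hydroxy ynones give the 6,6'-unsubstituted bis(dihydropyranone) F3. A TBSOTf-promoted vinylogous Mukaiyama–Michael addition of the silyl dienol ether F4 (from 13 with LiN(iPr)2 and TBSCl) at C8a and C8a'' gives the bis(silyl enol ether) F5. Saegusa–Ito oxidation with Pd(OAc)2 restores the C4a=C8a double bonds and gives 20.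

3) Step 8.
- What may go wrong: stalling after the first acylation because the second amide is flanked by two branched centres, deprotonation at C3 or C3'' followed by β-elimination of silanolate, or base-induced N–O fragmentation of the amide.
- Fallback (sets out from 12, returns at 18): a change of oxidation level. iBu2AlH at −78 °C reduces both amides to the dialdehyde F6. The far more electrophilic aldehydes take up dianion 17 at −78 °C in a double aldol addition to give the bis(β-hydroxy ketone) F7, whose carbinol configuration is irrelevant. Dess–Martin periodinane then oxidises both carbinols to the β-diketones of 18.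

Further compounds
F1 | step 10 | dimethyl 4,4'-{(2S,3R,2'R,3'S)-2-(4-methoxyphenyl)-2'-[4-(methoxymethoxy)phenyl]-4,4'-dioxo-2,2',3,3'-tetrahydro-[3,3'-bipyran]-6,6'-diyl}bis(3-oxobutanoate) | COc1ccc([C@H]2OC(CC(=O)CC(=O)OC)=CC(=O)[C@@H]2[C@@H]2C(=O)C=C(CC(=O)CC(=O)OC)O[C@H]2c2ccc(OCOC)cc2)cc1
F2 | step 9 | (4R,5S)-4-[(S)-(4-methoxyphenyl)(triethylsilyloxy)methyl]-5-{(R)-[4-(methoxymethoxy)phenyl](triethylsilyloxy)methyl}octa-1,7-diyne-3,6-dione | COc1ccc([C@@H](O[Si](CC)(CC)CC)[C@H](C(=O)C#C)[C@H](C(=O)C#C)[C@@H](O[Si](CC)(CC)CC)c2ccc(OCOC)cc2)cc1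
F3 | step 9 | (2S,3R,2'R,3'S)-2-(4-methoxyphenyl)-2'-[4-(methoxymethoxy)phenyl]-2,2',3,3'-tetrahydro-[3,3'-bipyran]-4,4'-dione | COc1ccc([C@H]2OC=CC(=O)[C@@H]2[C@@H]2C(=O)C=CO[C@H]2c2ccc(OCOC)cc2)cc1
F4 | step 9 | tert-butyl[(2,2-dimethyl-6-methylidene-1,3-dioxin-4-yl)oxy]dimethylsilane | C=C1C=C(O[Si](C)(C)C(C)(C)C)OC(C)(C)O1
F5 | step 9 | bis(tert-butyldimethylsilyl enol ether) of the double Michael adduct (3,3'-linked 3,6-dihydro-2H-pyrans, C8a and C8a'' configuration undefined) | COc1ccc([C@H]2OC(CC3=CC(=O)OC(C)(C)O3)C=C(O[Si](C)(C)C(C)(C)C)[C@@H]2[C@@H]2C(O[Si](C)(C)C(C)(C)C)=CC(CC3=CC(=O)OC(C)(C)O3)O[C@H]2c2ccc(OCOC)cc2)cc1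
F6 | step 8 | (2R,3S)-2-[(S)-(4-methoxyphenyl)(triethylsilyloxy)methyl]-3-{(R)-[4-(methoxymethoxy)phenyl](triethylsilyloxy)methyl}butanedial | COc1ccc([C@@H](O[Si](CC)(CC)CC)[C@H](C=O)[C@H](C=O)[C@@H](O[Si](CC)(CC)CC)c2ccc(OCOC)cc2)cc1
F7 | step 8 | bis(β-hydroxy ketone) from double aldol addition of 17 to F6 (C4 and C4'' carbinols undefined) | COc1ccc([C@@H](O[Si](CC)(CC)CC)[C@H](C(O)CC(=O)CC2=CC(=O)OC(C)(C)O2)[C@H](C(O)CC(=O)CC2=CC(=O)OC(C)(C)O2)[C@@H](O[Si](CC)(CC)CC)c2ccc(OCOC)cc2)cc1
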